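Late in grey and amber you watch target fall while starting material remains, and the difference between the two is what to watch.

| flask | starting material | partner | remark | time |
|---|---|---|---|---|
| grey | 0.30 M | 0.20 M | run made earlier |  |
| amber | 0.65 M | 0.20 M | run made earlier |  |
| teal | 0.40 M | 0.40 M | run made earlier |  |
| Tuesday's | 0.80 M | 0.600 M |  | 25 h |
| Thursday's | 0.40 M | 0.200 M |  | 25 h |

| run | time / h | target / % | side product / % | starting material / % |
|---|---|---|---|---|
| grey | 2.00 | 46.0 | 4.4 | 49.1 |
| grey | 3.00 | 50.1 | 7.8 | 42.5 |
| grey | 6.00 | 54.6 | 12.7 | 32.0 |
| grey | 10.0 | 54.5 | 19.4 | 26.1 |
| grey | 15.0 | 52.2 | 27.1 | 20.8 |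
| grey | 25.0 | 47.0 | 36.5 | 16.0 |
| amber | 2.00 | 26.9 | 7.8 | 65.5 |
| amber | 3.00 | 24.6 | 11.9 | 63.8 |
| amber | 6.00 | 20.2 | 19.9 | 58.2 |
| amber | 10.0 | 15.2 | 31.0 | 53.1 |
| amber | 15.0 | 11.8 | 38.0 | 51.2 |
| amber | 25.0 | 6.2 | 48.5 | 45.4 |
| teal | 5.00 | 74.7 | 12.6 | 13.1 |
| teal | 10.0 | 77.3 | 17.0 | 6.0 |
| teal | 15.0 | 76.5 | 19.8 | 3.0 |
| teal | 20.0 | 76.8 | 21.7 | 2.1 |
| teal | 25.0 | 77.5 | 21.5 | 2.4 |

(readings scatter by 0.5 percentage points)

- percent here means starting material units held: one side product counts as two
- the numbers in the tables scatter by 0.5 percentage points (one standard deviation)

- the flask that ends with the higher share of target in all that became target or side product, or "neither" when 2 percentage points or less lies between them (Tuesday's / Thursday's / neither)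
- share of target in all that became target or side product, Tuesday's
- share of target in all that became target or side product, Thursday's

Set grey beside Thursday's, which has the same partner charge but 0.100 M more starting material. In amber, target plus half the side product already reads 0.200 M at 2.00 h, which matches the partner charged, the limiting reagent. After that, amber's readings fit a second step that removes one target and one starting material each time, so c(target) minus c(starting material) stays put.

Tuesday's has 0.400 M of target floor, twice the charged c(partner) less the charged c(starting material). Grey's floor is 0.100 M, and its last readings give a difference of 0.0930 M and a share of 56.3%. Thursday's has twice its partner matching its starting material, so its floor is zero and its target falls in step with its starting material.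

My reckoning joins the two ends. Amber's fall from 10.0 h to 25.0 h reads a second-step constant of 0.187 /M/h. As an estimate I take the first step, starting material with partner to target, as instant, since amber's balance above is reached by 2.00 h, short against 25 h. In Tuesday's, the ratio c(starting material)/c(target) stands at 0.333 after that step and is then multiplied by 0.154. That leaves 0.0217 M of starting material and a share of 54.2%. In Thursday's, target stands at 0.200 M after that step and 1/c(target) then grows steadily, reaching 0.103 M of target and a share of 34.9%.

The forecast names Tuesday's, with 52% and 34%, holding that “target decays only while A remains”, A being the starting material. My figures lie slightly higher.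

The flask gives 53.8% for Tuesday's and 36.1% for Thursday's, so the answer is Tuesday's.

    starting material + partner → target, rate k1*[starting material]^1.5*[partner] (k = 7.30 /M^1.5/h)
    starting material + target → side product (k = 0.180 /M/h)

At 25.0 h in Tuesday's, target is made at 0.0195 of the rate at which it is used, net, and its half-life by the second step, 180 h, is long against the 25 h run. Tuesday's holds target above starting material by 0.397 M against its floor of 0.400 M. The neighbour of Tuesday's charged with 0.24 M of partner has a negative floor of −0.320 M, which puts starting material ahead of target by 40.0% of the starting material charged. At 25.0 h that neighbour holds 44.6% starting material and 4.58% target, a share of 8.26%.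

The data were generated by integration for an exercise; noise was put on by code.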